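**Assumption:** the SMILES encodes (2S) at C2 and a (2E) side-chain alkene; geranyl acetate, resorcinol and catechol diacetate are taken as the commercial, achiral starting materials.

## Retrosynthetic overview

1. Prokinawan (19) comes from (2S)-flavanone triacetate 18 by lipase-mediated removal of three phenolic acetates, so the finished flavanone never sees acid or base.
2. The C2–aryl bond and the only stereocentre come from a Rh-catalysed asymmetric 1,4-addition of boronic acid 17 to chromone 14.
3. Chromone 13/14 comes from o-hydroxyacetophenone 11 via an enaminone. The acetyl group sits ortho to the single free OH of the C2-symmetric phenol 9, so the chain can only end up at C6, not C8.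
4. Phenol 9 comes from resorcinol bis-MOM ether by directed ortho-metalation/allylation with bromide 5, then sterically controlled Ir C–H borylation/oxidation para to the chain.
5. Bromide 5 comes from geranyl acetate by selective hydration of the distal alkene. Ring order: A ring bought, pyranone ring closed in step 11, B ring attached in step 15.

## Forward route

**Step 1**
Reactants: 1, geranyl acetate
Product: 2, (2E)-7-hydroxy-3,7-dimethyloct-2-en-1-yl acetate
Conditions: Hg(OAc)2, THF/H2O (1:1), rt; then NaBH4, aq NaOH, 0 °C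
Reagents that add atoms: water, O
Why: Oxymercuration–demercuration gives Markovnikov hydration of the distal 6,7-alkene only, because the allylic acetate deactivates the 2,3-alkene; the (2E) geometry is untouched.

**Step 2**
Reactants: 2
Product: 3, (2E)-3,7-dimethyl-7-(triethylsilyloxy)oct-2-en-1-yl acetate
Conditions: TESOTf, 2,6-lutidine, CH2Cl2, −78 → 0 °C
Reagents that add atoms: triethylsilyl triflate, CC[Si](CC)(CC)OS(=O)(=O)C(F)(F)F
Why: Silyl triflate silylation masks the tertiary alcohol so it cannot quench the aryl-metal reagent in step 6.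

**Step 3**
Reactants: 3
Product: 4, (2E)-3,7-dimethyl-7-(triethylsilyloxy)oct-2-en-1-ol
Conditions: K2CO3, MeOH, 0 °C → rt
Reagents that add atoms: none
Why: Base-catalysed transesterification removes the primary acetate; the tertiary TES ether is stable to carbonate/methanol.

**Step 4**
Reactants: 4
Product: 5, (6E)-8-bromo-2,6-dimethyl-2-(triethylsilyloxy)oct-6-ene
Conditions: MsCl, Et3N, THF, −40 °C; then LiBr, THF, 0 °C (used crude)
Reagents that add atoms: lithium bromide, [Li+].[Br-]
Why: Mesylation then SN2 displacement by bromide at the primary allylic carbon gives the bromide without acid, keeping the E-alkene and the silyl ether.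

**Step 5**
Reactants: 6, resorcinol
Product: 7, 1,3-bis(methoxymethoxy)benzene
Conditions: NaH, MOMCl, DMF, 0 °C → rt
Reagents that add atoms: chloromethyl methyl ether, COCCl
Why: Williamson-type O-alkylation installs two MOM ethers that serve as both protecting groups and ortho-directing groups.

**Step 6**
Reactants: 7 (1.3 equiv); 5
Product: 8, 2-[(2E)-3,7-dimethyl-7-(triethylsilyloxy)oct-2-en-1-yl]-1,3-bis(methoxymethoxy)benzene
Conditions: n-BuLi, THF, 0 °C → rt; CuBr·SMe2, −40 °C; then 5, −40 °C → rt
Reagents that add atoms: none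
Why: Directed ortho-metalation occurs only between the two OMOM groups, and the derived arylcopper alkylates the primary allylic bromide by SN2 (linear product, E geometry retained).

**Step 7**
Reactants: 8
Product: 9, 4-[(2E)-3,7-dimethyl-7-(triethylsilyloxy)oct-2-en-1-yl]-3,5-bis(methoxymethoxy)phenol
Conditions: [Ir(OMe)(cod)]2 (1.5 mol %), dtbpy, B2pin2, THF, 65 °C; then 30% H2O2, aq NaOH, 0 °C
Reagents that add atoms: hydrogen peroxide, OO (B2pin2 is transient)
Why: Ir-catalysed C–H borylation is sterically controlled and selects the only C–H with no ortho substituent (para to the chain); oxidation of the boronate gives a phenol whose two ortho positions are equivalent.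

**Step 8**
Reactants: 9
Product: 10, 2-iodo-3,5-bis(methoxymethoxy)-4-[(2E)-3,7-dimethyl-7-(triethylsilyloxy)oct-2-en-1-yl]phenol
Conditions: NIS (1.0 equiv), CH2Cl2, −40 → 0 °C, dark
Reagents that add atoms: N-iodosuccinimide, O=C1CCC(=O)N1I
Why: Electrophilic aromatic iodination of the phloroglucinol-type ring is far faster than attack on the alkene and can only go ortho to the free OH, since para is blocked.

**Step 9**
Reactants: 10
Product: 11, 1-{6-hydroxy-2,4-bis(methoxymethoxy)-3-[(2E)-3,7-dimethyl-7-(triethylsilyloxy)oct-2-en-1-yl]phenyl}ethan-1-one (free OH flanked by acetyl and H; chain between the two OMOM groups)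
Conditions: PdCl2(PPh3)2 (5 mol %), tributyl(1-ethoxyvinyl)stannane, toluene, 95 °C; then 5% aq oxalic acid, THF, rt
Reagents that add atoms: tributyl(1-ethoxyvinyl)stannane, CCCC[Sn](CCCC)(CCCC)C(=C)OCC; water, O
Why: Stille coupling with an acetyl-anion equivalent, then mild enol-ether hydrolysis, puts the acetyl group exactly at the iodinated carbon without organolithiums or Lewis acids.

**Step 10**
Reactants: 11
Product: 12, (2E)-3-(dimethylamino)-1-{6-hydroxy-2,4-bis(methoxymethoxy)-3-[(2E)-3,7-dimethyl-7-(triethylsilyloxy)oct-2-en-1-yl]phenyl}prop-2-en-1-one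
Conditions: DMF-DMA (3 equiv), toluene, 85 °C
Reagents that add atoms: N,N-dimethylformamide dimethyl acetal, COC(OC)N(C)C
Why: Condensation of the methyl ketone with the formamide acetal gives the enaminone, the standard one-carbon homologation towards 2-unsubstituted chromones.

**Step 11**
Reactants: 12
Product: 13, 5,7-dihydroxy-6-[(2E)-7-hydroxy-3,7-dimethyloct-2-en-1-yl]-4H-chromen-4-one
Conditions: conc. HCl (2 equiv), CH2Cl2, 0 °C, 15 min (ring closure); then 2 M HCl, MeOH/THF/H2O, rt → 40 °C (MOM and TES removal)
Reagents that add atoms: none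
Why: Acid-promoted intramolecular addition–elimination closes the pyranone through the only free phenol before any MOM group is lost, fixing the chain at C6; continued acidolysis then removes both MOM acetals and the TES ether at this achiral stage.

**Step 12**
Reactants: 13
Product: 14, 5-hydroxy-6-[(2E)-7-hydroxy-3,7-dimethyloct-2-en-1-yl]-4-oxo-4H-chromen-7-yl acetate
Conditions: Ac2O (1.1 equiv), pyridine, CH2Cl2, 0 °C
Reagents that add atoms: acetic anhydride, CC(=O)OC(C)=O
Why: Chemoselective O-acetylation takes the acidic 7-OH only; the hydrogen-bonded 5-OH and the tertiary alcohol do not react without DMAP.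

**Step 13**
Reactants: 15, 1,2-phenylene diacetate (catechol diacetate)
Product: 16, 4-(4,4,5,5-tetramethyl-1,3,2-dioxaborolan-2-yl)-1,2-phenylene diacetate
Conditions: [Ir(OMe)(cod)]2 (1 mol %), dtbpy, B2pin2, MTBE, 60 °C
Reagents that add atoms: bis(pinacolato)diboron, CC1(C)OB(OC1(C)C)B1OC(C)(C)C(C)(C)O1
Why: Sterically controlled Ir C–H borylation of a symmetric 1,2-disubstituted arene gives only the 4-boronate and tolerates aryl esters.

**Step 14**
Reactants: 16
Product: 17, [3,4-bis(acetyloxy)phenyl]boronic acid
Conditions: NaIO4, THF/H2O (4:1), rt; then 1 M HCl, rt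
Reagents that add atoms: water, O
Why: Oxidative cleavage of pinacol releases the free boronic acid under mildly acidic conditions that leave the aryl acetates intact.

**Step 15**
Reactants: 14; 17 (3 equiv)
Product: 18, (2S)-2-[3,4-bis(acetyloxy)phenyl]-5-hydroxy-6-[(2E)-7-hydroxy-3,7-dimethyloct-2-en-1-yl]-4-oxo-3,4-dihydro-2H-chromen-7-yl acetate
Conditions: [Rh(OH)(cod)]2 (2.5 mol %), (S)-MeO-F12-BIPHEP (5.5 mol %), toluene/H2O (10:1), 40 °C
Reagents that add atoms: none
Why: Hayashi–Miyaura Rh-catalysed asymmetric 1,4-addition delivers the aryl group to the Re face of chromone C2, setting (2S). The (S)-ligand is chosen by analogy with (S)-BINAP giving (S)-3-arylcyclohexanones; the sense must be confirmed by CD or chiral HPLC, and the (R)-ligand is equally available. The base-free medium keeps the acetates and avoids retro-oxa-Michael racemisation.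

**Step 16**
Reactants: 18
Product: 19, Prokinawan, (2S)-2-(3,4-dihydroxyphenyl)-5,7-dihydroxy-6-[(2E)-7-hydroxy-3,7-dimethyloct-2-en-1-yl]-2,3-dihydro-4H-chromen-4-one
Conditions: lipase (serine hydrolase; immobilised Candida antarctica lipase B, Novozym 435), n-BuOH (20 equiv), MTBE/THF (4:1), 40 °C, N2
Reagents that add atoms: none
Why: Lipase-catalysed transesterification (alcoholysis) removes the three phenolic acetates at neutral pH, so C2 cannot epimerise through the chalcone and the hydroxy-alkenyl chain sees no acid.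

## Compound list

1 | geranyl acetate | CC(=O)OC/C=C(\C)CCC=C(C)C | starting material
2 | (2E)-7-hydroxy-3,7-dimethyloct-2-en-1-yl acetate | CC(=O)OC/C=C(\C)CCCC(C)(C)O | intermediate
3 | (2E)-3,7-dimethyl-7-(triethylsilyloxy)oct-2-en-1-yl acetate | CC(=O)OC/C=C(\C)CCCC(C)(C)O[Si](CC)(CC)CC | intermediate
4 | (2E)-3,7-dimethyl-7-(triethylsilyloxy)oct-2-en-1-ol | OC/C=C(\C)CCCC(C)(C)O[Si](CC)(CC)CC | intermediate
5 | (6E)-8-bromo-2,6-dimethyl-2-(triethylsilyloxy)oct-6-ene | BrC/C=C(\C)CCCC(C)(C)O[Si](CC)(CC)CC | intermediate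
6 | resorcinol | Oc1cccc(O)c1 | starting material
7 | 1,3-bis(methoxymethoxy)benzene | COCOc1cccc(OCOC)c1 | intermediate
8 | 2-[(2E)-3,7-dimethyl-7-(triethylsilyloxy)oct-2-en-1-yl]-1,3-bis(methoxymethoxy)benzene | COCOc1cccc(OCOC)c1C/C=C(\C)CCCC(C)(C)O[Si](CC)(CC)CC | intermediate
9 | 4-[(2E)-3,7-dimethyl-7-(triethylsilyloxy)oct-2-en-1-yl]-3,5-bis(methoxymethoxy)phenol | COCOc1cc(O)cc(OCOC)c1C/C=C(\C)CCCC(C)(C)O[Si](CC)(CC)CC | intermediate
10 | 2-iodo-3,5-bis(methoxymethoxy)-4-[(2E)-3,7-dimethyl-7-(triethylsilyloxy)oct-2-en-1-yl]phenol | COCOc1cc(O)c(I)c(OCOC)c1C/C=C(\C)CCCC(C)(C)O[Si](CC)(CC)CC | intermediate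
11 | 1-{6-hydroxy-2,4-bis(methoxymethoxy)-3-[(2E)-3,7-dimethyl-7-(triethylsilyloxy)oct-2-en-1-yl]phenyl}ethan-1-one | COCOc1cc(O)c(C(C)=O)c(OCOC)c1C/C=C(\C)CCCC(C)(C)O[Si](CC)(CC)CC | intermediate
12 | (2E)-3-(dimethylamino)-1-{6-hydroxy-2,4-bis(methoxymethoxy)-3-[(2E)-3,7-dimethyl-7-(triethylsilyloxy)oct-2-en-1-yl]phenyl}prop-2-en-1-one | COCOc1cc(O)c(C(=O)/C=C/N(C)C)c(OCOC)c1C/C=C(\C)CCCC(C)(C)O[Si](CC)(CC)CC | intermediate
13 | 5,7-dihydroxy-6-[(2E)-7-hydroxy-3,7-dimethyloct-2-en-1-yl]-4H-chromen-4-one | O=c1ccoc2cc(O)c(C/C=C(\C)CCCC(C)(C)O)c(O)c12 | intermediate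
14 | 5-hydroxy-6-[(2E)-7-hydroxy-3,7-dimethyloct-2-en-1-yl]-4-oxo-4H-chromen-7-yl acetate | CC(=O)Oc1cc2occc(=O)c2c(O)c1C/C=C(\C)CCCC(C)(C)O | intermediate
15 | 1,2-phenylene diacetate | CC(=O)Oc1ccccc1OC(C)=O | starting material
16 | 4-(4,4,5,5-tetramethyl-1,3,2-dioxaborolan-2-yl)-1,2-phenylene diacetate | CC(=O)Oc1ccc(B2OC(C)(C)C(C)(C)O2)cc1OC(C)=O | intermediate
17 | [3,4-bis(acetyloxy)phenyl]boronic acid | CC(=O)Oc1ccc(B(O)O)cc1OC(C)=O | intermediate
18 | (2S)-2-[3,4-bis(acetyloxy)phenyl]-5-hydroxy-6-[(2E)-7-hydroxy-3,7-dimethyloct-2-en-1-yl]-4-oxo-3,4-dihydro-2H-chromen-7-yl acetate | C/C(=C\Cc1c(OC(C)=O)cc2c(c1O)C(=O)C[C@@H](c1ccc(OC(C)=O)c(OC(C)=O)c1)O2)CCCC(C)(C)O | intermediate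
19 | Prokinawan | C/C(=C\Cc1c(O)cc2c(c1O)C(=O)C[C@@H](c1ccc(O)c(O)c1)O2)CCCC(C)(C)O | target

## Summary

Total steps: 16. Longest linear sequence: 13 (steps 1–4, 6–12, 15, 16).

Steps most likely to fail, with fallbacks:

1. **Step 15 (Rh asymmetric 1,4-addition).** The free, chelating 5-OH may slow the catalyst, and the substrate carries acetates. Fallback: condense ketone 11 with 3,4-bis(methoxymethoxy)benzaldehyde (Claisen–Schmidt) and cyclise the 2'-hydroxychalcone with NaOAc to the racemic 6-substituted flavanone, where regiochemistry is still fixed by the single free OH. Then recover the (2S)-ketone by Noyori-type Rh/TsDPEN transfer-hydrogenation kinetic resolution and deprotect.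

2. **Step 11 (acidic ring closure and MOM/TES removal).** The ortho-phenol/alkene pair can cyclise to a chroman, and the tertiary alcohol can solvolyse. Fallback: use SEM ethers instead of MOM from step 5 (same metalation and borylation chemistry), close the chromone in warm AcOH, and remove SEM and TES with fluoride (TBAF/DMPU), avoiding strong protic acid.

3. **Step 9 (Stille acetylation of a hindered, very electron-rich, unprotected iodophenol).** Fallback: skip steps 8–10. Ortho-formylate phenol 9 (MgCl2, Et3N, paraformaldehyde), add ethynylmagnesium bromide, oxidise with MnO2 and close the o-hydroxyaryl ynone by amine-triggered 6-endo cyclisation to the bis-MOM chromone, then deprotect with acid to 13.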